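## Structural features

Atom labels used throughout:
- Cyclopentene ring: C1(Et)=C2–C3(Me)–C3a–C7a.
- Cyclohexene ring: C3a–C4(Me)=C5–C6–C7–C7a.
- Side chain on C6: C1'H=C2'(Me)–C3'H=C4'H–Ph.
- Cα is the carbinol carbon of the auxiliary alcohol.

The two rings share the C3a–C7a bond and form a bicyclo[4.3.0]nona-diene. H3a and H7a are anti, so the fusion is trans.

Five stereocentres are contiguous (C3, C3a, C7a, C7, C6). The C3-methyl, the C3a–C4 bond and the C7a–C7 bond alternate faces around the five-membered ring (all-trans). The C6 and C7 methyl groups are cis, so the carboxyl and the dienyl chain are also cis.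

C6 and C7 are adjacent all-carbon quaternary centres. C6 is doubly allylic and C7 carries a neopentyl-type acid. No centre is epimerisable, so a stereochemical error cannot be repaired later.

Fragile groups:
- The styryl diene is sensitive to acid, light, oxidants and metathesis catalysts.
- The γ,δ-unsaturated acid can lactonise onto C4=C5 or C1=C2 under strong acid.

The real difficulty is the C6–C7 bond, its two configurations relative to C7a, and the trans fusion. The trans fusion forbids closing the six-membered ring at C3a or C7a of a preformed cyclopentene, because such closures give cis.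

The key step exploits the array C(=O)–C7–C6–C5=C4. This is a γ,δ-unsaturated acid, which is the retron of an ester-enolate [3,3] shift whose new σ-bond is exactly C6–C7.

The route in one sentence: an Ireland–Claisen rearrangement of the ester formed from an all-trans cyclopentenylpropanoic acid and an enantiopure iododienyl carbinol forges the C6–C7 bond and both quaternary centres. The six-membered ring is closed afterwards at the remote C4=C5 bond.

## Logic of the disconnections

**28 ⇒ 26 + 27.**
- Cut: the C2'–C3' sp2–sp2 bond.
- Reason: the styryl diene would compete for a metathesis catalyst and is the most labile part of the molecule.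
- Gain: the side chain shrinks to a three-carbon iodoalkenyl group that is inert to bases and ruthenium carbenes.
- Demand: a stereoretentive cross-coupling that tolerates a free hindered acid.

**26 ⇒ 25.**
- Cut: C4=C5.
- Reason: this is the ring bond most remote from the fusion, so the trans relationship can be set beforehand on the cyclopentene by intermolecular anti additions.
- Gain: the bicycle becomes a cyclopentene with an open chain.
- Demand: ring-closing metathesis between a 1,1-disubstituted alkene and a propenyl group on a quaternary carbon, with C1=C2 and the iodoalkene as spectators.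

**25 ⇒ 21 (key).**
- Cut: C6–C7.
- Reason: this is the most hindered bond and carries both quaternary centres. A concerted six-centre shift forms it under geometric control rather than steric approach control.
- Gain: the problem splits into an acid with three easy ring stereocentres and an alcohol with one purchased stereocentre.
- Demand: a defined ketene acetal geometry, a chair array, and clean 1,3-chirality transfer from Cα.

**21 ⇒ 11 + 20.**
- Cut: the ester C–O bond.
- Reason and gain: this makes the route convergent, with two fragments of similar size.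
- Demand: a mild acylation of an acid-sensitive secondary dienyl alcohol. The configuration at C7 is irrelevant.

**11 ⇒ 10 ⇒ 9 ⇒ 7.**
- Cut: C1–ethyl and C3–methyl.
- Reason: a conjugate methyl addition to the enone gives the C1 enolate regiospecifically. Trapping it as the triflate fixes the C1=C2 position.
- Gain: two alkyl groups and one stereocentre are removed.
- Demand: attack anti to the neighbouring isopropenyl group.

**7 ⇒ 6 ⇒ 3 + 4 ⇒ 1 + 2.**
- Cut: C7a–C7 and C3a–C4.
- Reason: these are vicinal anti additions on a 4-silyloxycyclopentenone. The bought C3–O centre directs C3a, C3a directs C7a, and the oxygen then leaves to unveil the enone.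
- Gain: commercial materials are reached.
- Demand: regiospecific enolate alkylation without loss of the β-silyloxy group.

**20 ⇒ 18 ⇒ 16 + 17 ⇒ 14 ⇒ 12.**
- Cut: C6–C1' (sp2–sp), the two C–I bonds and the alkyne methyl.
- Reason: syn hydrometalation of methyl-capped alkynes gives both E-trisubstituted alkenes.
- Demand: zirconium must go to the methyl-bearing alkyne carbon each time.

## Other disconnections considered

**Alternative 1:** cut C3a–C7a and C6–C7 together, in an intramolecular Diels–Alder reaction of the open-chain polyene acid A1. This is the first idea, since the cyclohexene retron and an all-E diene and dienophile map directly onto 28. Grounds for preferring the chosen plan: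
- The three-atom tether contains C1=C2, which must have C7a and C3 cis. A1 therefore holds a (2E,4Z)-dienoate, and its C3–H is placed for a 1,5-hydrogen shift that would erase the only stereocentre.
- That single centre would have to control facial and endo/exo selection for four new centres in one irreversible event.
- The diene terminus C6 is fully substituted, which raises the cost of the s-cis conformer.
- A stereodefined hexaene needs an iterative olefination sequence of comparable length, carrying a light- and acid-sensitive chain throughout.

**Alternative 2:** cut C6–C7 transannularly. The ten-membered dienyl lactone A2 would contract through its silyl ketene acetal to the vinyl acid A3. This closes the ring and sets C6 and C7 at once. Grounds for preferring the chosen plan: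
- A2 requires a medium-ring lactonisation on a trans-disubstituted cyclopentene.
- The ring, not the conditions, dictates the endocyclic ketene acetal geometry. A chair array would need one trans double bond inside the ten-membered ring.
- A3 carries only a vinyl group at C6. Its conversion into the side chain would need oxidative cleavage in the presence of two more electron-rich trisubstituted alkenes, plus several further steps.

**Alternative 3:** cut C3a–C7a, C1–C2 and C2–C3, with C2 coming from carbon monoxide. A Pauson–Khand bicyclisation of the dienyne A4 would give the dienone A5. The C1=C2/H7a array would then follow by 1,2-reduction and reductive allylic transposition. Both rings close in one step. Grounds for preferring the chosen plan: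
- A4 already contains the C6–C7 array, so the hardest problem stays unsolved.
- C3a would form under the influence only of quaternary carbons whose substituent pairs are of similar size.
- A conjugated 1,2-disubstituted alkene is a poor partner for this reaction.
- The C3a–H of A5 is γ to the enone and allylic, which invites migration of C4=C5 into conjugation.

Key step: step 12

Assumption: C7 in 6–11 and 21 is formed as a mixture of epimers and is left undefined in the SMILES, because step 12 planarises it. Compounds 1, 2, 4, 12, 17 and 27 are taken as commercial.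

## Steps

Step 1
Reactants: 1 (R)-4-(tert-butyldimethylsilyloxy)cyclopent-2-en-1-one; 2 prop-1-en-2-ylmagnesium bromide
Product: 3 (3S,4R)-4-(tert-butyldimethylsilyloxy)-3-(prop-1-en-2-yl)-1-(trimethylsilyloxy)cyclopent-1-ene
Conditions: 2, CuBr·SMe2 (10 mol %), TMSCl, DMPU, THF, −78 °C
Reagents that add atoms: chlorotrimethylsilane, C[Si](C)(C)Cl
Why: Copper-catalysed, silyl-chloride-accelerated conjugate addition; the nucleophile should enter anti to the C3 silyloxy group and so set C3a, and O-silylation stores the enolate regiospecifically at C1=C7a.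

Step 2
Reactants: 3; 4 methyl 2-bromopropanoate (racemic)
Product: 6 methyl 2-[(1S,2S,3R)-3-(tert-butyldimethylsilyloxy)-5-oxo-2-(prop-1-en-2-yl)cyclopentyl]propanoate (C7 epimers), via lithium enolate 5 (not isolated)
Conditions: MeLi, THF, 0 °C; then 4, DMPU, −78 → −30 °C
Reagents that add atoms: methyllithium, [Li]C (supplies the lithium of 5 only)
Why: Regiospecific enolate generation from a silyl enol ether followed by SN2 alkylation with an α-halo ester; the electrophile should approach anti to the adjacent isopropenyl group and set C7a trans, while the TBS ether is inert to MeLi.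

Step 3
Reactants: 6
Product: 7 methyl 2-[(1S,5S)-2-oxo-5-(prop-1-en-2-yl)cyclopent-3-en-1-yl]propanoate (C7 epimers)
Conditions: DBU, CH2Cl2, 0 °C, short contact
Reagents that add atoms: none
Why: E1cB loss of the β-silyloxy group (the PGE-to-PGA type dehydration) unveils the C2=C3 enone; C3a and C7a are untouched, and the trans arrangement is also the thermodynamic one at the enolisable C7a.

Step 4
Reactants: 7
Product: 9 methyl 2-[(1S,4S,5S)-4-methyl-5-(prop-1-en-2-yl)-2-(trifluoromethylsulfonyloxy)cyclopent-2-en-1-yl]propanoate (C7 epimers), via lithium enolate 8 (not isolated)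
Conditions: MeLi, CuI, Et2O, 0 °C; 7, −78 °C; then N-(5-chloro-2-pyridyl)bis(trifluoromethanesulfonimide), THF, −78 → 0 °C
Reagents that add atoms: lithium dimethylcuprate, [Li+].C[Cu-]C; N-(5-chloro-2-pyridyl)bis(trifluoromethanesulfonimide), O=S(=O)(N(c1ccc(Cl)cn1)S(=O)(=O)C(F)(F)F)C(F)(F)F
Why: Cuprate conjugate addition with O-sulfonylation of the resulting enolate; methyl should add anti to the neighbouring C3a isopropenyl group (setting C3), and the enolate is formed only toward C2, which fixes the future C1=C2 bond.

Step 5
Reactants: 9
Product: 10 methyl 2-[(1S,4R,5S)-2-ethyl-4-methyl-5-(prop-1-en-2-yl)cyclopent-2-en-1-yl]propanoate (C7 epimers)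
Conditions: Et2Zn, PdCl2(dppf) (5 mol %), THF, 50 °C
Reagents that add atoms: diethylzinc, CC[Zn]CC
Why: Negishi sp2–sp3 coupling of an alkenyl triflate; the wide-bite-angle ligand should favour reductive elimination over β-hydride loss, and the ester and alkenes are inert to the organozinc.

Step 6
Reactants: 10
Product: 11 2-[(1S,4R,5S)-2-ethyl-4-methyl-5-(prop-1-en-2-yl)cyclopent-2-en-1-yl]propanoic acid (C7 epimers)
Conditions: LiOH, THF/MeOH/H2O, 40 °C; then cold 1 M HCl to pH 3
Reagents that add atoms: lithium hydroxide, [Li+].[OH-]
Why: Saponification of a secondary methyl ester; epimerisation at C7 is without consequence, and the brief cold acidification avoids lactonisation onto the isopropenyl group.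

Step 7
Reactants: 12 (R)-but-3-yn-2-ol
Product: 14 (R)-pent-3-yn-2-ol, via dilithium salt 13 (not isolated)
Conditions: n-BuLi (2.1 equiv), THF, −78 → −20 °C; MeI (1.05 equiv), DMPU, −78 °C → rt; H2O
Reagents that add atoms: n-butyllithium, [Li]CCCC (supplies the lithium of 13 only); iodomethane, CI
Why: Alkylation of an alkynol dianion; the acetylide carbon is far more nucleophilic than the alkoxide, and the carbinol centre is not touched.

Step 8
Reactants: 14
Product: 16 (2R,3E)-4-iodopent-3-en-2-ol, via O,C-bis(chlorozirconocene) adduct 15 (not isolated)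
Conditions: Cp2Zr(H)Cl (2.3 equiv), THF, rt → 40 °C, dark; I2, −78 → 0 °C; H2O
Reagents that add atoms: chlorobis(cyclopentadienyl)hydridozirconium, [H][Zr](Cl)(C1C=CC=C1)C1C=CC=C1 (zirconium groups of 15 only); iodine, II
Why: Hydrozirconation–iodinolysis; syn addition under equilibrating conditions should place zirconium on the less hindered methyl-bearing alkyne carbon, and iodinolysis with retention gives the E-iodide with Cα trans to iodine.

Step 9
Reactants: 16; 17 propyne
Product: 18 (2R,3E)-4-methylhept-3-en-5-yn-2-ol
Conditions: 17 (excess), PdCl2(PPh3)2 (3 mol %), CuI (6 mol %), Et3N, THF, 0 °C → rt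
Reagents that add atoms: none
Why: Sonogashira coupling of an alkenyl iodide, which proceeds with retention of the alkene geometry and tolerates the free alcohol.

Step 10
Reactants: 18
Product: 20 (2R,3E,5E)-6-iodo-4-methylhepta-3,5-dien-2-ol, via O,C-bis(chlorozirconocene) adduct 19 (not isolated)
Conditions: Cp2Zr(H)Cl (2.3 equiv), THF, rt, dark; I2, −78 → 0 °C; H2O
Reagents that add atoms: chlorobis(cyclopentadienyl)hydridozirconium, [H][Zr](Cl)(C1C=CC=C1)C1C=CC=C1 (zirconium groups of 19 only); iodine, II
Why: Hydrozirconation–iodinolysis of the enyne; the alkyne reacts in preference to the trisubstituted alkene, zirconium should again take the methyl-bearing carbon away from the branched alkenyl group, and syn addition sets the E geometry of C1'=C2'.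

Step 11
Reactants: 11; 20
Product: 21 (2R,3E,5E)-6-iodo-4-methylhepta-3,5-dien-2-yl 2-[(1S,4R,5S)-2-ethyl-4-methyl-5-(prop-1-en-2-yl)cyclopent-2-en-1-yl]propanoate (C7 epimers)
Conditions: DCC, DMAP (cat.), CH2Cl2, 0 °C → rt
Reagents that add atoms: none
Why: Steglich esterification under neutral conditions, which spares the ionisable dienyl carbinol; acylation occurs at oxygen, so Cα keeps its R configuration.

Step 12
Reactants: 21
Product: 25 (2R,3R,4E)-2-[(1R,4R,5S)-2-ethyl-4-methyl-5-(prop-1-en-2-yl)cyclopent-2-en-1-yl]-3-[(1E)-2-iodoprop-1-en-1-yl]-2,3-dimethylhex-4-enoic acid, via lithium (Z)-enolate 22 (not isolated), via (Z)-trimethylsilyl ketene acetal 23 (not isolated), via trimethylsilyl ester 24 (not isolated)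
Conditions: LDA (1.3 equiv), THF/DMPU 4:1, −78 °C; TMSCl; −78 °C → rt, then 60 °C; cold 1 M HCl
Reagents that add atoms: lithium diisopropylamide, [Li+].CC(C)[N-]C(C)C (lithium of 22 only); chlorotrimethylsilane, C[Si](C)(C)Cl (silyl group of 23 and 24 only)
Why: Ireland–Claisen rearrangement (ester-enolate [3,3] shift), the standard reaction type for adjacent quaternary carbons, used here as the fragment union. LDA removes H7, and in the dipolar medium the open deprotonation transition state should turn the bulky ring carbon C7a away from the secondary allyloxy group, so silylation gives the Z-acetal 23 with C7a cis to OSi. 23 then rearranges suprafacially through the six-centre chair C7=C(OSi)–O–Cα–C5=C6, Cα–O breaking as C6–C7 forms, and the new ester carbonyl pays for the lost diene conjugation and the congestion. No ring is closed: the step joins the two halves at the most hindered bond and leaves closure to step 13. C6 is controlled by Cα, whose methyl must sit equatorial because the axial alternative meets the C6 methyl (cis to Cα in the 3E alkene) in a 1,3-diaxial contact, so the R centre is transferred to one face of C5=C6 and ends as the E-propenyl group. C7 is controlled by the acetal geometry within the same chair: Z-acetal plus E-alkene places the two methyl groups anti across the forming bond, which after ring closure is the C6-Me/C7-Me cis, carboxyl/alkenyl cis pattern. The resident centre C7a should reinforce this, since with H7a eclipsing the acetal double bond the reacting face is flanked by C3a (whose isopropenyl points to the far side of the ring) while ethyl-bearing C1 screens the other face. The selectivities needed are acetal geometry and chair over boat, secured by the size gap between methyl and cyclopentenyl and by the acyclic E-alkene; the iodoalkene, C1=C2 and the isopropenyl group have no 1,5-relationship to the acetal and stay spectators.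

Step 13
Reactants: 25
Product: 26 (1R,3aR,4R,5R,7aS)-3-ethyl-5-[(1E)-2-iodoprop-1-en-1-yl]-1,4,5,7-tetramethyl-3a,4,5,7a-tetrahydro-1H-indene-4-carboxylic acid
Conditions: (H2IMes)Cl2Ru=CH(2-iPrO-C6H4) (10 mol %), toluene (2 mM), 80 °C, argon sparge
Reagents that add atoms: none
Why: Ring-closing metathesis between the C3a isopropenyl and the C6 propenyl group forms C4=C5 with loss of propene; the two quaternary carbons pre-fold the chain, the six-membered ring is the only unstrained closure, and the trisubstituted iodoalkene and C1=C2 are too hindered to engage, so no stereocentre is touched.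

Step 14
Reactants: 26; 27 (E)-2-phenylvinylboronic acid
Product: 28 zyggomphic acid B, (1R,3aR,4R,5S,7aS)-3-ethyl-1,4,5,7-tetramethyl-5-[(1E,3E)-2-methyl-4-phenylbuta-1,3-dien-1-yl]-3a,4,5,7a-tetrahydro-1H-indene-4-carboxylic acid
Conditions: 27 (1.5 equiv), Pd(PPh3)4 (5 mol %), aq NaOH (3 equiv), THF, 50 °C, dark; then pH 4 buffer
Reagents that add atoms: none
Why: Suzuki–Miyaura alkenyl–alkenyl coupling with retention at both partners gives the 1'E,3'E diene; the acid is carried as its carboxylate, and the iodine-bearing carbon lies trans to the bulky C6, so it stays accessible.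

## Compound list

1 | (R)-4-(tert-butyldimethylsilyloxy)cyclopent-2-en-1-one | O=C1C[C@@H](O[Si](C)(C)C(C)(C)C)C=C1 | starting material
2 | prop-1-en-2-ylmagnesium bromide | CC(=C)[Mg]Br | starting material
3 | (3S,4R)-4-(tert-butyldimethylsilyloxy)-3-(prop-1-en-2-yl)-1-(trimethylsilyloxy)cyclopent-1-ene | C[Si](C)(C)OC1=C[C@@H](C(C)=C)[C@H](O[Si](C)(C)C(C)(C)C)C1 | intermediate
4 | methyl 2-bromopropanoate | COC(=O)C(C)Br | starting material
5 | lithium (3S,4R)-4-(tert-butyldimethylsilyloxy)-3-(prop-1-en-2-yl)cyclopent-1-en-1-olate | [Li+].[O-]C1=C[C@@H](C(C)=C)[C@H](O[Si](C)(C)C(C)(C)C)C1 | intermediate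
6 | methyl 2-[(1S,2S,3R)-3-(tert-butyldimethylsilyloxy)-5-oxo-2-(prop-1-en-2-yl)cyclopentyl]propanoate | O=C1C[C@@H](O[Si](C)(C)C(C)(C)C)[C@H](C(C)=C)[C@H]1C(C)C(=O)OC | intermediate
7 | methyl 2-[(1S,5S)-2-oxo-5-(prop-1-en-2-yl)cyclopent-3-en-1-yl]propanoate | O=C1C=C[C@H](C(C)=C)[C@H]1C(C)C(=O)OC | intermediate
8 | lithium enolate (C1=C2) of the 3-methyl adduct of 7, ring configuration as in 9 | [Li+].[O-]C1=C[C@@H](C)[C@H](C(C)=C)[C@H]1C(C)C(=O)OC | intermediate
9 | methyl 2-[(1S,4S,5S)-4-methyl-5-(prop-1-en-2-yl)-2-(trifluoromethylsulfonyloxy)cyclopent-2-en-1-yl]propanoate | O=S(=O)(OC1=C[C@@H](C)[C@H](C(C)=C)[C@H]1C(C)C(=O)OC)C(F)(F)F | intermediate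
10 | methyl 2-[(1S,4R,5S)-2-ethyl-4-methyl-5-(prop-1-en-2-yl)cyclopent-2-en-1-yl]propanoate | CCC1=C[C@@H](C)[C@H](C(C)=C)[C@H]1C(C)C(=O)OC | intermediate
11 | 2-[(1S,4R,5S)-2-ethyl-4-methyl-5-(prop-1-en-2-yl)cyclopent-2-en-1-yl]propanoic acid | CCC1=C[C@@H](C)[C@H](C(C)=C)[C@H]1C(C)C(=O)O | intermediate
12 | (R)-but-3-yn-2-ol | C[C@@H](O)C#C | starting material
13 | dilithium salt of (R)-but-3-yn-2-ol | [Li+].[Li+].C[C@@H]([O-])C#[C-] | intermediate
14 | (R)-pent-3-yn-2-ol | C[C@@H](O)C#CC | intermediate
15 | O,C-bis(chlorozirconocene) adduct of 14 (E-alkenylzirconium, Zr on C4) | C[C@@H](O[Zr](Cl)(C1C=CC=C1)C1C=CC=C1)/C=C(C)/[Zr](Cl)(C1C=CC=C1)C1C=CC=C1 | intermediate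
16 | (2R,3E)-4-iodopent-3-en-2-ol | C[C@@H](O)/C=C(C)/I | intermediate
17 | propyne | CC#C | starting material
18 | (2R,3E)-4-methylhept-3-en-5-yn-2-ol | C[C@@H](O)/C=C(C)/C#CC | intermediate
19 | O,C-bis(chlorozirconocene) adduct of 18 (3E,5E-dienylzirconium, Zr on C6) | C[C@@H](O[Zr](Cl)(C1C=CC=C1)C1C=CC=C1)/C=C(C)/C=C(C)/[Zr](Cl)(C1C=CC=C1)C1C=CC=C1 | intermediate
20 | (2R,3E,5E)-6-iodo-4-methylhepta-3,5-dien-2-ol | C[C@@H](O)/C=C(C)/C=C(C)/I | intermediate
21 | (2R,3E,5E)-6-iodo-4-methylhepta-3,5-dien-2-yl 2-[(1S,4R,5S)-2-ethyl-4-methyl-5-(prop-1-en-2-yl)cyclopent-2-en-1-yl]propanoate | CCC1=C[C@@H](C)[C@H](C(C)=C)[C@H]1C(C)C(=O)O[C@H](C)/C=C(C)/C=C(C)/I | intermediate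
22 | lithium (Z)-enolate of 21 (C7a cis to O–Li) | CCC1=C[C@@H](C)[C@H](C(C)=C)[C@H]1/C(C)=C(\[O-])O[C@H](C)/C=C(C)/C=C(C)/I.[Li+] | intermediate
23 | (Z)-trimethylsilyl ketene acetal of 21 (C7a cis to OSi) | CCC1=C[C@@H](C)[C@H](C(C)=C)[C@H]1/C(C)=C(\O[Si](C)(C)C)O[C@H](C)/C=C(C)/C=C(C)/I | intermediate
24 | trimethylsilyl ester of 25 | CCC1=C[C@@H](C)[C@H](C(C)=C)[C@H]1[C@@](C)(C(=O)O[Si](C)(C)C)[C@](C)(/C=C/C)/C=C(C)/I | intermediate
25 | (2R,3R,4E)-2-[(1R,4R,5S)-2-ethyl-4-methyl-5-(prop-1-en-2-yl)cyclopent-2-en-1-yl]-3-[(1E)-2-iodoprop-1-en-1-yl]-2,3-dimethylhex-4-enoic acid | CCC1=C[C@@H](C)[C@H](C(C)=C)[C@H]1[C@@](C)(C(=O)O)[C@](C)(/C=C/C)/C=C(C)/I | intermediate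
26 | (1R,3aR,4R,5R,7aS)-3-ethyl-5-[(1E)-2-iodoprop-1-en-1-yl]-1,4,5,7-tetramethyl-3a,4,5,7a-tetrahydro-1H-indene-4-carboxylic acid | CCC1=C[C@@H](C)[C@@H]2C(C)=C[C@](C)(/C=C(C)/I)[C@](C)(C(=O)O)[C@@H]12 | intermediate
27 | (E)-2-phenylvinylboronic acid | OB(O)/C=C/c1ccccc1 | starting material
28 | zyggomphic acid B | CCC1=C[C@@H](C)[C@@H]2C(C)=C[C@](C)(/C=C(C)/C=C/c3ccccc3)[C@](C)(C(=O)O)[C@@H]12 | target

## Step count and least certain steps

Total: 14 steps. Longest linear sequence: 10 steps (steps 1–6 and 11–14, from 1). Steps 7–10 form the four-step side branch.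

**Step 12 (key step).**
- Risk: incomplete control of the tetrasubstituted enolate geometry, because both α-substituents are carbon. Leakage through a boat array is also possible, because the chair is crowded at both termini. Either process erodes the C6/C7 relative configuration. A slow rearrangement would also let the ketene acetal decompose by loss of silyl alkoxide.
- Fallback: this sets the geometry by approach control on a ketene instead of by deprotonation. It sets out from 11 and 20. Oxalyl chloride with catalytic DMF converts 11 into the acid chloride F1. Triethylamine dehydrochlorinates F1 to the methyl(cyclopentenyl)ketene F2. LiHMDS converts 20 into the lithium alkoxide F3, which is added to F2 at −78 °C. Attack in the ketene plane from the side of the small methyl group should place the allyloxy group cis to methyl. That product is 22, where the route is rejoined (silylation to 23).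

**Step 2.**
- Risk: proton transfer between the enolate and the product, followed by enolate equilibration toward C2 and expulsion of the silyloxide before C–C bond formation. This is made more likely by slow displacement at a secondary bromide.
- Fallback: this installs the C7 unit before the conjugate addition. It sets out from 1. Iodine and pyridine give the 2-iodoenone F4. Zinc converts 4 into the Reformatsky reagent F5. A palladium-catalysed Negishi-type coupling of F4 with F5 gives the 2-substituted enone F6. Copper-catalysed addition of 2 to F6 and protonation of the enolate to the trans ketone comes back to the route at 6.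

**Step 13.**
- Risk: slow initiation, since both reacting alkenes are hindered (one 1,1-disubstituted, one internal on a quaternary carbon). Catalyst decay, intermolecular metathesis or alkene isomerisation could then overtake ring closure.
- Fallback: this changes the substrate so that a terminal vinyl group carries the carbene, at the price of giving up control by Cα and relying on the facial bias of C7a alone. It sets out from 11 and the commercial enynol (E)-3-methylpent-2-en-4-yn-1-ol F9. Dianion methylation gives the enynol F10. Hydrozirconation–iodinolysis gives the primary dienyl iodide alcohol F11. Esterification with 11 gives the ester F12. The rearrangement of step 12 gives the vinyl acid F13. Ring closure of F13, with loss of ethene, returns to the route at 26.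

**Step 3.**
- Risk: γ-deprotonation at the doubly allylic C3a by the amidine, leading to migration of the enone double bond into conjugation with the isopropenyl group and loss of C3a.
- Fallback: this separates deprotection from elimination, so that only a weak base acts on a good leaving group. It sets out from 6. HF·pyridine gives the β-hydroxy ketone F7. Mesyl chloride and triethylamine at −20 °C give the mesylate F8, which eliminates under the same conditions. The route is rejoined at 7.

## Further compounds

F1 | step 12 | 2-[(1S,4R,5S)-2-ethyl-4-methyl-5-(prop-1-en-2-yl)cyclopent-2-en-1-yl]propanoyl chloride | CCC1=C[C@@H](C)[C@H](C(C)=C)[C@H]1C(C)C(=O)Cl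
F2 | step 12 | methyl(cyclopentenyl)ketene, ring configuration as in 11 | CCC1=C[C@@H](C)[C@H](C(C)=C)[C@H]1C(C)=C=O
F3 | step 12 | lithium (2R,3E,5E)-6-iodo-4-methylhepta-3,5-dien-2-olate | [Li+].C[C@@H]([O-])/C=C(C)/C=C(C)/I
F4 | step 2 | (R)-4-(tert-butyldimethylsilyloxy)-2-iodocyclopent-2-en-1-one | O=C1C[C@@H](O[Si](C)(C)C(C)(C)C)C=C1I
F5 | step 2 | bromo(1-methoxy-1-oxopropan-2-yl)zinc | COC(=O)C(C)[Zn]Br
F6 | step 2 | methyl 2-[(3R)-3-(tert-butyldimethylsilyloxy)-5-oxocyclopent-1-en-1-yl]propanoate | O=C1C[C@@H](O[Si](C)(C)C(C)(C)C)C=C1C(C)C(=O)OC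
F7 | step 3 | methyl 2-[(1S,2S,3R)-3-hydroxy-5-oxo-2-(prop-1-en-2-yl)cyclopentyl]propanoate | O=C1C[C@@H](O)[C@H](C(C)=C)[C@H]1C(C)C(=O)OC
F8 | step 3 | methyl 2-[(1S,2S,3R)-3-(methylsulfonyloxy)-5-oxo-2-(prop-1-en-2-yl)cyclopentyl]propanoate | O=C1C[C@@H](OS(C)(=O)=O)[C@H](C(C)=C)[C@H]1C(C)C(=O)OC
F9 | step 13 | (E)-3-methylpent-2-en-4-yn-1-ol | OC/C=C(C)/C#C
F10 | step 13 | (E)-3-methylhex-2-en-4-yn-1-ol | OC/C=C(C)/C#CC
F11 | step 13 | (2E,4E)-5-iodo-3-methylhexa-2,4-dien-1-ol | OC/C=C(C)/C=C(C)/I
F12 | step 13 | (2E,4E)-5-iodo-3-methylhexa-2,4-dien-1-yl 2-[(1S,4R,5S)-2-ethyl-4-methyl-5-(prop-1-en-2-yl)cyclopent-2-en-1-yl]propanoate | CCC1=C[C@@H](C)[C@H](C(C)=C)[C@H]1C(C)C(=O)OC/C=C(C)/C=C(C)/I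
F13 | step 13 | vinyl analogue of 25 (C6 bears vinyl in place of propenyl, configuration as in 25) | CCC1=C[C@@H](C)[C@H](C(C)=C)[C@H]1[C@@](C)(C(=O)O)[C@](C)(C=C)/C=C(C)/I
A1 | alternative 1 | open-chain polyene acid (C7=C7a E, C1=C2 with C7a and C3 cis, remaining alkenes E, C3 as in 28) | OC(=O)/C(C)=C/C(CC)=C\[C@@H](C)/C=C(C)/C=C(C)/C=C(C)/C=C/c1ccccc1
A2 | alternative 2 | ten-membered dienyl lactone trans-fused to the cyclopentene (C7 undefined) | CCC1=C[C@@H](C)[C@H]2[C@H]1C(C)C(=O)OC/C=C(C)\C=C2\C
A3 | alternative 2 | C6-vinyl bicyclic acid | CCC1=C[C@@H](C)[C@@H]2C(C)=C[C@](C)(C=C)[C@](C)(C(=O)O)[C@@H]12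
A4 | alternative 3 | open-chain dienyne methyl ester carrying the C6/C7 array | CCC#C[C@@](C)(C(=O)OC)[C@@](C)(/C=C(C)/C=C/c1ccccc1)/C=C(C)\C=C\C
A5 | alternative 3 | bicyclic dienone (C2 ketone, C1=C7a) methyl ester | CCC1=C2[C@H]([C@H](C)C1=O)C(C)=C[C@](C)(/C=C(C)/C=C/c3ccccc3)[C@]2(C)C(=O)OC
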